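(The earlier runs and the new flask were computed for an exercise; noise was put on by code.)

Percent of the substrate charged is the unit of my ledger. Substrate is the limiting reagent in north-west, with 1.60 equiv of reagent, and reagent is limiting in south-west, with 0.530 equiv.

| flask | substrate | reagent | free catalyst | remark | time |
|---|---|---|---|---|---|
| Monday's | 0.088 M | 1.05 equiv | 0.1 mol% | run made earlier |  |
| Sunday's | 0.29 M | 1.05 equiv | 0.1 mol% | run made earlier |  |
| Tuesday's | 0.25 M | 0.79 equiv | 0.1 mol% | run made earlier |  |
| west | 0.25 M | 1.05 equiv | 0.1 mol% |  | 4.0 min |
| south | 0.12 M | 1.05 equiv | 0.1 mol% |  | 4.0 min |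
| south-west | 0.060 M | 0.530 equiv | 0.1 mol% |  | 4.0 min |
| south-east | 0.25 M | 1.60 equiv | 0.15 mol% |  | 4.0 min |
| north-west | 0.25 M | 1.60 equiv | 0.2 mol% |  | 4.0 min |

- Monday's (time / s: target / %, substrate / %): 10.0: 1.0, 98.5; 30.0: 3.2, 96.8; 60.0: 6.7, 92.6; 80.0: 8.8, 90.9; 120: 14.4, 86.9
- Sunday's (time / s: target / %, substrate / %): 10.0: 2.2, 97.3; 30.0: 9.0, 91.6; 60.0: 17.4, 83.3; 80.0: 22.9, 78.0; 120: 32.0, 68.0
- Tuesday's (time / s: target / %, substrate / %): 10.0: 2.9, 97.3; 20.0: 4.6, 95.6; 30.0: 8.3, 92.1; 60.0: 14.7, 85.3; 120: 28.4, 72.1

(standard deviation of a reading: 0.5 percentage points)

- the earlier runs were read with a standard deviation of 0.5 percentage points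

- the flasks put in order of amount of target, in percent of the substrate charged, best first, at 4.0 min (west / south / south-west / south-east / north-west)
- the amount of target, in percent of the substrate charged of the flask you put first, at 4.0 min
- the amount of target, in percent of the substrate charged of the flask you put last, at 4.0 min

My books have two entries, substrate left and target made. At the last readings they add to 101 % on Monday, 100 % on Sunday and 100 % on Tuesday, so with a scatter of 0.5 points per reading I open no third entry. Next comes the rate of transfer between the entries. The curves are nearly straight on a first-order plot, so I take the logarithm of one over the part not yet target, then divide by the time and by the molarity of catalyst charged. The last readings give 14.7 M⁻¹ s⁻¹ for Monday, 11.1 M⁻¹ s⁻¹ for Sunday and 11.1 M⁻¹ s⁻¹ for Tuesday. Tuesday's, with 0.79 equiv of reagent and 0.25 M of substrate, matches Sunday's, with 1.05 equiv and 0.29 M, so I book reagent as a ceiling and not as a rate term. Monday's reading is higher, so the mean below is a rough figure read from scattered runs. I call the mean, 12.3 M⁻¹ s⁻¹, the turnover constant: the first-order rate of target formation per molar catalyst charged. Loading is 0.1 mol% on Monday, Sunday and Tuesday alike, so its being first order in catalyst is my assumption.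

The flasks then rank by catalyst molarity: north-west, south-east, west, south, south-west. At 4.0 min north-west's books read 77.2 % target and 22.8 % substrate. South-west reaches 16.2 %, under the cap of 0.530 equiv that one reagent per target, again my assumption, would set.

The forecast gives north-west > south-east > west > south > south-west, with 70 % and 19 %, saying “I take the catalyst order as about 0.8”; its top is lower than mine and its low is higher.

The flasks give north-west > south-east > west > south > south-west, with 82.2 % in north-west and 15.9 % in south-west.

    catalyst intermediate A → by-product + catalyst intermediate B (k = 283 s⁻¹)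
    substrate + catalyst intermediate C ⇌ catalyst intermediate D (K = 1.43 M⁻¹, k = 74.8 M⁻¹ s⁻¹)
    catalyst intermediate B → catalyst intermediate C (k = 17.4 s⁻¹)
    catalyst intermediate D → free catalyst + target (k = 18.8 s⁻¹)
    reagent + free catalyst → catalyst intermediate A (k = 79.5 M⁻¹ s⁻¹)

Booked the same way, north-west's result gives a turnover constant of 14.4 M⁻¹ s⁻¹, higher than mine. The 17.8 % of substrate still open in north-west comes from two things acting together, the back reaction of catalyst intermediate D to substrate and catalyst intermediate C and the reading at that time. Without that back step north-west reaches 99.7 % at the same reading, and with it, left until 40.0 min, north-west reaches 100 %.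

For south-west read at 1.5 min, the turnover constant gives 6.43 % target, and the computed flask holds 6.37 %.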